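**Strategy.** Everything rests on cutting both C1–C2 bonds, those joining each ketone carbon to its first chain methylene. The feature exploited is the 2,6-dihydroxyaryl ketone motif. In rings C and D the carbon bearing C1 lies between two hydroxylated carbons, so C1 can be purchased as the CHO carbon of 2,6-dihydroxybenzaldehyde. One ortho oxygen, once deprotonated, serves as a built-in anchor guiding rhodium to the formyl C–H bond. A single twofold hydroacylation then joins two aldehyde molecules to the terminal C2=C3 alkenes of the precursor, a biphenyl (rings A and B) with two oct-7-enyl chains and four methylated catechol oxygens. This gives both linear ketones with rings C and D unprotected. BBr3 finally unmasks the catechols.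

Key step: step 6

Assumption: the biaryl axis carries only two ortho substituents (oxygen at C2, alkyl at C2'), so it is taken as freely rotating. The target has no stereocentre and nothing stereochemical has to be controlled.

Remark on chain length: an oct-7-enyl chain (eight carbons) plus the formyl carbon gives the nine-carbon C1–C9 chain between rings C or D and the biphenyl.

Step 1
Reactants: 1 2-bromo-6-methoxyphenol; 2 (3,4-dimethoxyphenyl)boronic acid
Product: 3 3,3',4'-trimethoxybiphenyl-2-ol, that is 2-(3,4-dimethoxyphenyl)-6-methoxyphenol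
Conditions: Pd(dppf)Cl2 (3 mol%), K2CO3 (3 equiv), 1,4-dioxane/H2O 4:1, 90 °C, argon
Reagents that add atoms: none
Why: Suzuki–Miyaura coupling forms the ring A–ring B bond, aqueous carbonate conditions tolerate a free ortho-bromophenol, and the hydroxyl is kept free on purpose because it steers the next step.

Step 2
Reactants: 3 3,3',4'-trimethoxybiphenyl-2-ol
Product: 4 2',5-dibromo-3,4',5'-trimethoxybiphenyl-2-ol
Conditions: NBS (2.05 equiv), MeCN, 0 °C to rt, dark
Reagents that add atoms: N-bromosuccinimide, O=C1CCC(=O)N1Br
Why: Electrophilic aromatic bromination should hit the two most nucleophilic carbons, since in ring A the free C2 hydroxyl outranks the C3 methoxy group and, with both its ortho positions occupied, directs to para C5, while ring B reacts like any 4-substituted veratrole, para to the 3'-methoxy group at the carbon next to the biaryl bond (renumbered C2'); a fully methylated ring A would tend to react para to its C3 methoxy group instead, which is why methylation comes afterwards.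

Step 3
Reactants: 4 2',5-dibromo-3,4',5'-trimethoxybiphenyl-2-ol
Product: 5 2',5-dibromo-2,3,4',5'-tetramethoxybiphenyl
Conditions: MeI (1.5 equiv), K2CO3 (2 equiv), DMF, 40 °C
Reagents that add atoms: iodomethane, CI
Why: Williamson etherification of the phenoxide with MeI removes the only acidic proton before the organozinc and rhodium/base steps and leaves four identical masks that fall in one final operation.

Step 4
Reactants: 6 8-bromooct-1-ene
Product: 7 oct-7-en-1-ylzinc bromide (LiCl-solubilised THF solution, titrated and carried on as such)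
Conditions: Zn dust (1.5 equiv, activated with BrCH2CH2Br 5 mol% and Me3SiCl 1 mol%), LiCl (1.5 equiv), THF, 50 °C
Reagents that add atoms: zinc, [Zn]
Why: LiCl-promoted direct insertion of zinc metal into a primary alkyl bromide is well established, and the alkene sits six methylenes away, so cyclisation of any transient radical is too slow to compete.

Step 5
Reactants: 5 2',5-dibromo-2,3,4',5'-tetramethoxybiphenyl; 7 oct-7-en-1-ylzinc bromide (3 equiv)
Product: 8 2,3,4',5'-tetramethoxy-2',5-di(oct-7-en-1-yl)biphenyl
Conditions: Pd(OAc)2 (4 mol%), SPhos (8 mol%), THF, rt to 50 °C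
Reagents that add atoms: none
Why: In this twofold Negishi sp3–sp2 coupling the bulky electron-rich biarylphosphine speeds insertion of zerovalent palladium into both electron-rich C–Br bonds, including the hindered C2'–Br, and speeds reductive elimination ahead of β-hydride elimination, while the methyl ethers and remote alkenes ignore the mild organozinc.

Step 6
Reactants: 8 2,3,4',5'-tetramethoxy-2',5-di(oct-7-en-1-yl)biphenyl; 9 2,6-dihydroxybenzaldehyde (3 equiv)
Product: 10 9,9'-(2,3,4',5'-tetramethoxybiphenyl-2',5-diyl)bis[1-(2,6-dihydroxyphenyl)nonan-1-one]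
Conditions: [Rh(cod)Cl]2 (5 mol%), bis(dicyclohexylphosphino)methane (dcpm, 10 mol%), K3PO4 (20 mol%), degassed 1,2-dichloroethane, 80 °C, sealed tube
Reagents that add atoms: none
Why: K3PO4 deprotonates one of the two equivalent phenols of 9, the phenoxide replaces chloride on dcpm-ligated monovalent rhodium, and the metal so positioned inserts into the adjacent formyl C–H bond to give a five-membered O,C-chelated acyl hydride of trivalent rhodium. A terminal alkene of 8 then coordinates and inserts into Rh–H with the metal ending on the unsubstituted carbon C2, C–C reductive elimination forges C1–C2, and proton exchange with fresh 9 frees the ketone so that the cycle repeats at the second, remote chain. The closest known reaction type is the chelation-assisted intermolecular hydroacylation of unactivated 1-alkenes with salicylaldehydes under rhodium/phosphine/base catalysis. No ring is closed and no stereocentre is created. The step needs linear over branched insertion, which the bulky cyclohexyl groups and narrow bite angle of dcpm favour by penalising a secondary alkylrhodium, and it needs hydroacylation to outrun decarbonylation, which the chelate favours by leaving no free site for CO extrusion. On the substrate side, the methyl ethers of 8 remove every acidic or chelating catechol site that could compete for rhodium or base, the two alkenes are too far apart to bind one metal together, either hydroxyl of 9 can direct while the other stays hydrogen-bonded to the carbonyl, and the excess of 9 drives both additions.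

Step 7
Reactants: 10 9,9'-(2,3,4',5'-tetramethoxybiphenyl-2',5-diyl)bis[1-(2,6-dihydroxyphenyl)nonan-1-one]
Product: 11 9,9'-(2,3,4',5'-tetrahydroxybiphenyl-2',5-diyl)bis[1-(2,6-dihydroxyphenyl)nonan-1-one] (CNP0305015.0)
Conditions: BBr3 (12 equiv), CH2Cl2, −78 °C to rt, argon; then ice-water, EtOAc extraction under argon
Reagents that add atoms: none
Why: In this Lewis-acid aryl methyl ether cleavage BBr3 binds each methoxy oxygen and bromide removes the methyl group by SN2, the adjacent oxygens of each catechol help through cyclic borates, and the hydrogen-bonded aryl ketones are only chelated reversibly and are released on hydrolysis.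

**Compound list**

| No. | Name | SMILES | Role |
|---|---|---|---|
| 1 | 2-bromo-6-methoxyphenol | COc1cccc(Br)c1O | starting material |
| 2 | (3,4-dimethoxyphenyl)boronic acid | COc1ccc(B(O)O)cc1OC | starting material |
| 3 | 3,3',4'-trimethoxybiphenyl-2-ol | COc1cccc(-c2ccc(OC)c(OC)c2)c1O | intermediate |
| 4 | 2',5-dibromo-3,4',5'-trimethoxybiphenyl-2-ol | COc1cc(Br)cc(-c2cc(OC)c(OC)cc2Br)c1O | intermediate |
| 5 | 2',5-dibromo-2,3,4',5'-tetramethoxybiphenyl | COc1cc(Br)cc(-c2cc(OC)c(OC)cc2Br)c1OC | intermediate |
| 6 | 8-bromooct-1-ene | C=CCCCCCCBr | starting material |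
| 7 | oct-7-en-1-ylzinc bromide | C=CCCCCCC[Zn]Br | intermediate |
| 8 | 2,3,4',5'-tetramethoxy-2',5-di(oct-7-en-1-yl)biphenyl | C=CCCCCCCc1cc(OC)c(OC)c(-c2cc(OC)c(OC)cc2CCCCCCC=C)c1 | intermediate |
| 9 | 2,6-dihydroxybenzaldehyde | O=Cc1c(O)cccc1O | starting material |
| 10 | 9,9'-(2,3,4',5'-tetramethoxybiphenyl-2',5-diyl)bis[1-(2,6-dihydroxyphenyl)nonan-1-one] | O=C(CCCCCCCCc1cc(OC)c(OC)c(-c2cc(OC)c(OC)cc2CCCCCCCCC(=O)c2c(O)cccc2O)c1)c1c(O)cccc1O | intermediate |
| 11 | 9,9'-(2,3,4',5'-tetrahydroxybiphenyl-2',5-diyl)bis[1-(2,6-dihydroxyphenyl)nonan-1-one] | O=C(CCCCCCCCc1cc(O)c(O)c(-c2cc(O)c(O)cc2CCCCCCCCC(=O)c2c(O)cccc2O)c1)c1c(O)cccc1O | target |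

Total step count: 7.
Longest linear sequence: 6 (steps 1, 2, 3, 5, 6, 7). Step 4 is a one-step side branch.

**Steps most likely to fail**

**Step 6.** Four things may go wrong:
- competing branched insertion;
- inward migration of the double bonds through reversible Rh–H addition;
- decarbonylation of the aldehyde;
- stalling after the first addition.

Any shortfall in site selectivity counts twice because two chains must react. The fallback sets out from 8 and comes back at 11.
- Linear-selective hydroformylation (Rh(acac)(CO)2, Xantphos, CO/H2 1:1, 20 bar, toluene, 80 °C) should give 9,9'-(2,3,4',5'-tetramethoxybiphenyl-2',5-diyl)dinonanal F1.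
- Directed ortho-lithiation of 1,3-dimethoxybenzene (n-BuLi, THF, 0 °C) provides (2,6-dimethoxyphenyl)lithium F2.
- F2 adds to both formyl groups at −78 °C to give 9,9'-(2,3,4',5'-tetramethoxybiphenyl-2',5-diyl)bis[1-(2,6-dimethoxyphenyl)nonan-1-ol] F3. Its carbinol stereoisomers do not matter.
- Dess–Martin oxidation in CH2Cl2 gives 9,9'-(2,3,4',5'-tetramethoxybiphenyl-2',5-diyl)bis[1-(2,6-dimethoxyphenyl)nonan-1-one] F4.
- BBr3 in CH2Cl2 then cleaves all eight methyl ethers to give 11.

**Step 5.** Oxidative addition may be slow at the hindered, electron-rich C2'–Br bond. β-Hydride elimination from the alkylpalladium intermediate may also cause hydrodebromination and chain-walking of the terminal alkene. The fallback sets out from 5 and comes back at 8. It replaces the organozinc by an organoborane of different origin.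
- Octa-1,7-diene in fivefold excess is monohydroborated with 9-BBN-H in THF, and the surplus diene is stripped off. This gives 9-(oct-7-en-1-yl)-9-borabicyclo[3.3.1]nonane F5.
- F5 is coupled twice with 5 in a B-alkyl Suzuki–Miyaura reaction (Pd(dppf)Cl2, K3PO4, DMF/THF/H2O, 60 °C). The chelating bisphosphine holds back β-hydride elimination.

**Step 7.** Cleavage of the crowded C2 ether may be incomplete, and the freed catechols may be oxidised by air during the acidic boron work-up. The fallback sets out from 4 and comes back at 11. It changes the catechol masks before the chains are installed.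
- BBr3 on the robust dibromide 4 gives 2',5-dibromobiphenyl-2,3,4',5'-tetraol F6.
- BnBr/K2CO3 in DMF under argon gives 2,3,4',5'-tetrakis(benzyloxy)-2',5-dibromobiphenyl F7.
- Negishi coupling with 7 as in step 5 gives 2,3,4',5'-tetrakis(benzyloxy)-2',5-di(oct-7-en-1-yl)biphenyl F8.
- Hydroacylation with 9 as in step 6 gives 9,9'-[2,3,4',5'-tetrakis(benzyloxy)biphenyl-2',5-diyl]bis[1-(2,6-dihydroxyphenyl)nonan-1-one] F9.
- Hydrogenolysis (H2 1 atm, Pd/C, EtOAc/EtOH, rt) then frees 11 under neutral, oxygen-free conditions. This is feasible because no alkene remains at that stage and the chelated aryl ketones are slow to reduce.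

**Further compounds**
F1 | step 6 | 9,9'-(2,3,4',5'-tetramethoxybiphenyl-2',5-diyl)dinonanal | O=CCCCCCCCCc1cc(OC)c(OC)c(-c2cc(OC)c(OC)cc2CCCCCCCCC=O)c1
F2 | step 6 | (2,6-dimethoxyphenyl)lithium | [Li]c1c(OC)cccc1OC
F3 | step 6 | 9,9'-(2,3,4',5'-tetramethoxybiphenyl-2',5-diyl)bis[1-(2,6-dimethoxyphenyl)nonan-1-ol], mixture of stereoisomers at the two carbinol carbons | COc1cccc(OC)c1C(O)CCCCCCCCc1cc(OC)c(OC)c(-c2cc(OC)c(OC)cc2CCCCCCCCC(O)c2c(OC)cccc2OC)c1
F4 | step 6 | 9,9'-(2,3,4',5'-tetramethoxybiphenyl-2',5-diyl)bis[1-(2,6-dimethoxyphenyl)nonan-1-one] | COc1cccc(OC)c1C(=O)CCCCCCCCc1cc(OC)c(OC)c(-c2cc(OC)c(OC)cc2CCCCCCCCC(=O)c2c(OC)cccc2OC)c1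
F5 | step 5 | 9-(oct-7-en-1-yl)-9-borabicyclo[3.3.1]nonane | C=CCCCCCCB1C2CCCC1CCC2
F6 | step 7 | 2',5-dibromobiphenyl-2,3,4',5'-tetraol | Oc1cc(Br)cc(-c2cc(O)c(O)cc2Br)c1O
F7 | step 7 | 2,3,4',5'-tetrakis(benzyloxy)-2',5-dibromobiphenyl | Brc1cc(OCc2ccccc2)c(OCc2ccccc2)c(-c2cc(OCc3ccccc3)c(OCc3ccccc3)cc2Br)c1
F8 | step 7 | 2,3,4',5'-tetrakis(benzyloxy)-2',5-di(oct-7-en-1-yl)biphenyl | C=CCCCCCCc1cc(OCc2ccccc2)c(OCc2ccccc2)c(-c2cc(OCc3ccccc3)c(OCc3ccccc3)cc2CCCCCCC=C)c1
F9 | step 7 | 9,9'-[2,3,4',5'-tetrakis(benzyloxy)biphenyl-2',5-diyl]bis[1-(2,6-dihydroxyphenyl)nonan-1-one] | O=C(CCCCCCCCc1cc(OCc2ccccc2)c(OCc2ccccc2)c(-c2cc(OCc3ccccc3)c(OCc3ccccc3)cc2CCCCCCCCC(=O)c2c(O)cccc2O)c1)c1c(O)cccc1O
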